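**Retrosynthetic overview** (labdane numbering: ring A = C1–C5/C10, ring B = C5–C10, C19 = 4β-CH2O, C18 = 4α-CH3)

1. The butenolide chain is attached last: C12–C13 by B-alkyl Suzuki coupling with 4-bromofuran-2(5H)-one, C9–C11 by Stille vinylation of a C9 enol triflate that also fixes the C8=C9 alkene.
2. The C2 and C6 carbinols come from face-selective hydride reductions; C19–OH and C1H2 come from SmI2 cleavage of a temporary C1–O–C19 ether bridge next to the C2 ketone.
3. Key disconnection: ring A by an enantioselective Diels–Alder union of 2,6-dimethyl-1,4-benzoquinone (all of ring B with both methyls) and 3-methyl-5-(triisopropylsilyloxy)-2H-pyran (C1–C4, C18, C19). C1–C10 bonds first and the C4–C5 bond closes ring A at the quaternary carbon C4.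
4. Enabling feature: the target is a cis-fused decalin (5β-H, 10β-CH3) with oxygen at C6 and sp2 C9, so ring B is a latent quinone. The C2 and C6 oxygens are 1,5-related through C3–C4–C5, so C4 is a diene terminus and C5 an enone α-carbon. The C19 oxygen is cis to H5 and the C10 methyl, so it can be tied to C1 as a pyran ring that locks the diene s-cis.
5. Ring order: ring B and the butenolide are bought; the temporary pyran ring is made first, ring A is closed onto ring B in step 4, and the pyran is opened in step 9.

Key step: step 4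

Remark (assumption on the chemistry): the (R)-oxazaborolidinium catalyst is assigned from the accepted α-C–H···O binding model for quinones (reaction on the face away from the catalyst phenyl group); its mirror image is the drop-in choice should the sense of induction prove opposite.

**Route**

Step 1
Reactants: 1 2H-pyran-3,5(4H,6H)-dione
Product: 2 5-ethoxy-2H-pyran-3(6H)-one
Conditions: EtOH, p-TsOH·H2O (cat.), benzene, reflux, Dean–Stark
Reagents that add atoms: ethanol, CCO
Why: Acid-catalysed vinylogous ester formation from the enolised symmetric 1,3-diketone with azeotropic removal of water should give a single product because both carbonyls are equivalent.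

Step 2
Reactants: 2 5-ethoxy-2H-pyran-3(6H)-one
Product: 4 5-methyl-2H-pyran-3(6H)-one, via lithium alkoxide adduct 3 (not isolated)
Conditions: MeLi, THF, −78 °C; then 1 M HCl, 0 °C to rt
Reagents that add atoms: methyllithium, [Li]C
Why: Stork–Danheiser alkylative transposition: 1,2-addition of MeLi to the vinylogous ester carbonyl, then acid hydrolysis of the enol ether and loss of water, should give the β-methyl enone; no stereocentre is formed.

Step 3
Reactants: 4 5-methyl-2H-pyran-3(6H)-one
Product: 6 3-methyl-5-(triisopropylsilyloxy)-2H-pyran, via lithium dienolate 5 (not isolated)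
Conditions: LiN(i-Pr)2, THF, −78 °C; i-Pr3SiOSO2CF3, −78 °C; cold pentane/aq. NaHCO3 work-up below −20 °C, used at once
Reagents that add atoms: triisopropylsilyl trifluoromethanesulfonate, CC(C)[Si](OS(=O)(=O)C(F)(F)F)(C(C)C)C(C)C
Why: Kinetic α′-deprotonation of the enone at the OCH2 between ring oxygen and carbonyl, then O-silylation (silyl dienol ether formation), should give the cross-conjugated 2-silyloxy diene, which is kept cold because a 2H-pyran can open by oxa-6π electrocyclic ring opening.

Step 4
Reactants: 6 3-methyl-5-(triisopropylsilyloxy)-2H-pyran; 7 2,6-dimethyl-1,4-benzoquinone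
Product: 8 oxa-bridged adduct (1β,19-epoxy; C2=C3 triisopropylsilyl enol ether; 4α-CH3; 5β-H; 10β-CH3; C6=O; C7=C8; C9=O)
Conditions: (R)-1-(2-methylphenyl)-3,3-diphenyltetrahydro-1H,3H-pyrrolo[1,2-c][1,3,2]oxazaborole (20 mol%), HN(SO2CF3)2 (20 mol%), CH2Cl2, −78 °C
Reagents that add atoms: none
Why: The protonated oxazaborolidine should bind the more basic, unhindered C6 carbonyl of 7 (α-C5–H···O contact), so the diene terminus C1, activated by the 2-silyloxy group, attacks the methyl-bearing β-carbon C10 first and the gem-disubstituted terminus C4 then bonds to C5, an asynchronous [4+2] whose lagging bond C4–C5 closes ring A. The closest known reaction type is the oxazaborolidinium-catalysed enantioselective Diels–Alder reaction of 2-silyloxy dienes with methyl-substituted 1,4-benzoquinones, which builds the angular-methyl quaternary centre in the same way, together with the known use of 2H-pyrans as 4π partners. Ring A is closed as a six-membered carbocycle by cycloaddition (in the stepwise limit a 6-endo Michael closure of the C5 enolate onto C4), and because the pyran is retained it sits inside a 2-oxabicyclo[2.2.2]octene whose O–C19 bridge spans C1 and C4. C5 and C10 are cis because addition to the quinone C=C is suprafacial; C4 is set by the endo rule, which places ring B under the C2=C3 bridge and therefore H5 and the C10 methyl on the side of the O–C19 bridge, so C19 ends cis to both (4β) and the methyl 4α; C1 is a bridgehead fixed by the same geometry and is later returned to CH2; the absolute sense comes from the catalyst phenyl group shielding one quinone face. The step needs regiocontrol (C4 to C5, not to C10), which avoidance of vicinal quaternary centres and the catalyst-induced polarisation of C10 should secure, endo selectivity, which the cyclic s-cis diene favours, and enantiofacial control from the catalyst. The pyran ring is what makes the step workable, since it locks the diene s-cis and holds the CH2O group in the inside position that an acyclic diene would resist.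

Step 5
Reactants: 8 oxa-bridged adduct
Product: 9 6α-alcohol (C9 enone kept; hydroxyl on the face of the C2=C3 bridge)
Conditions: NaBH4, CeCl3·7H2O, MeOH/CH2Cl2, −78 °C
Reagents that add atoms: none
Why: Luche 1,2-reduction should take place at C6 because C9 is screened on its exo face by the adjacent 10β-methyl and on its endo face by the bicyclooctene, and hydride should enter C6 from the exo (β) face away from the C2=C3 bridge to give the 6α-carbinol; this also removes the ketone that could later trigger retro-Michael opening of the C4–C5 bond.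

Step 6
Reactants: 9 6α-alcohol
Product: 10 6α-O-tert-butyldimethylsilyl ether of 9
Conditions: t-BuMe2SiOSO2CF3, 2,6-lutidine, CH2Cl2, −78 to 0 °C
Reagents that add atoms: tert-butyldimethylsilyl trifluoromethanesulfonate, CC(C)(C)[Si](C)(C)OS(=O)(=O)C(F)(F)F
Why: Silyl triflate silylation of a hindered secondary alcohol should proceed cleanly, the silyl enol ether and the enone being inert to these conditions.

Step 7
Reactants: 10 6α-O-tert-butyldimethylsilyl ether
Product: 12 C9 enol triflate (C8=C9–OSO2CF3; C7H2; 6α-OSiMe2t-Bu; C2=C3 triisopropylsilyl enol ether; 1β,19-epoxy), via lithium C9 enolate 11 (not isolated)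
Conditions: LiBH(s-Bu)3, THF, −78 °C; then N-(5-chloro-2-pyridyl)bis(trifluoromethanesulfonimide), −78 to 0 °C
Reagents that add atoms: N-(5-chloro-2-pyridyl)bis(trifluoromethanesulfonimide), FC(F)(F)S(=O)(=O)N(c1ccc(Cl)cn1)S(=O)(=O)C(F)(F)F
Why: Conjugate hydride reduction of the α-methyl, β-unsubstituted cyclohexenone by the bulky borohydride (1,2-attack at C9 is blocked by quaternary C10) should give the C8=C9 enolate regiospecifically, and its O-triflation (reductive enol triflation) fixes the tetrasubstituted alkene.

Step 8
Reactants: 12 C9 enol triflate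
Product: 13 bridged 2-ketone (1β,19-epoxy-2-oxo; C9 enol triflate; 6α-OSiMe2t-Bu)
Conditions: Bu4NF, AcOH, THF, −20 to 0 °C
Reagents that add atoms: none
Why: Buffered fluoride desilylation should cleave the silyl enol ether much faster than the hindered secondary silyl ether, and protonation at C3 unveils the C2 ketone as an α-alkoxy ketone.

Step 9
Reactants: 13 bridged 2-ketone
Product: 14 19-hydroxy-2-ketone (cis-decalin; C1H2; 4β-CH2OH; 4α-CH3; 6α-OSiMe2t-Bu; C9 enol triflate)
Conditions: SmI2 (2.5 equiv), THF/MeOH, −78 °C
Reagents that add atoms: none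
Why: SmI2 reduction of an α-alkoxy ketone should expel the C1–O bond, which lies nearly parallel to the carbonyl π system in the bicyclo[2.2.2]octanone, and protonation of the samarium enolate at C1 opens the temporary bridge to C19–OH and C1H2 while the alkenyl triflate and silyl ether are untouched at −78 °C.

Step 10
Reactants: 14 19-hydroxy-2-ketone
Product: 15 19-acetate of 14
Conditions: Ac2O, pyridine, 4-(dimethylamino)pyridine (cat.), CH2Cl2, 0 °C to rt
Reagents that add atoms: acetic anhydride, CC(=O)OC(C)=O
Why: Standard acylation of the only free hydroxyl, a primary neopentyl alcohol.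

Step 11
Reactants: 15 19-acetate 2-ketone
Product: 16 2α-alcohol (19-OAc; 6α-OSiMe2t-Bu; C9 enol triflate)
Conditions: LiBH(s-Bu)3, THF, −78 °C, quench at −78 °C
Reagents that add atoms: none
Why: In the chair–chair conformer of the cis-decalin that keeps the 6α-silyloxy group equatorial on ring B, C9 and the 4α-methyl are syn-axial on the α face of ring A, so the bulky hydride should attack C2 equatorially from the β face and give the 2α-carbinol (substrate-controlled ketone reduction), the hindered acetate surviving at −78 °C.

Step 12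
Reactants: 16 2α-alcohol
Product: 17 9-vinyl diene (C8=C9–CH=CH2; 2α-OH; 19-OAc; 6α-OSiMe2t-Bu)
Conditions: CH2=CHSnBu3, Pd(PPh3)4 (10 mol%), LiCl, CuCl, DMSO, 60 °C
Reagents that add atoms: tributyl(vinyl)stannane, C=C[Sn](CCCC)(CCCC)CCCC
Why: Stille coupling of a hindered alkenyl triflate accelerated by LiCl and CuCl should install C11–C12 under neutral conditions that spare the acetate and free hydroxyl.

Step 13
Reactants: 17 9-vinyl diene; 18 4-bromofuran-2(5H)-one
Product: 20 6-O-tert-butyldimethylsilyl ether of the target, via B-alkyl borane 19 (not isolated)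
Conditions: 9-borabicyclo[3.3.1]nonane (3 equiv), THF, 0 °C to rt; then 18, PdCl2[1,1′-bis(diphenylphosphino)ferrocene] (10 mol%), AsPh3, Cs2CO3, DMF/H2O, rt
Reagents that add atoms: none
Why: Anti-Markovnikov hydroboration of the monosubstituted vinyl group (the tetrasubstituted C8=C9 alkene is inert to this borane) followed by B-alkyl Suzuki–Miyaura coupling with the activated β-bromobutenolide should join C12 to C13, any O–B bond at the C2 hydroxyl being hydrolysed in the aqueous base.

Step 14
Reactants: 20 6-O-tert-butyldimethylsilyl ether of the target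
Product: 21 CNP0201970.1
Conditions: HF·pyridine, pyridine, THF, 0 °C to rt
Reagents that add atoms: none
Why: Fluoride cleavage of the secondary silyl ether under mildly acidic conditions should leave the acetate, the butenolide and the tetrasubstituted alkene intact.

**Compound list**

1 | 2H-pyran-3,5(4H,6H)-dione | O=C1COCC(=O)C1 | starting material
2 | 5-ethoxy-2H-pyran-3(6H)-one | CCOC1=CC(=O)COC1 | intermediate
3 | lithium 5-ethoxy-3-methyl-3,6-dihydro-2H-pyran-3-olate (not isolated) | CCOC1=CC(C)(O[Li])COC1 | intermediate
4 | 5-methyl-2H-pyran-3(6H)-one | CC1=CC(=O)COC1 | intermediate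
5 | lithium 5-methyl-2H-pyran-3-olate, cross-conjugated dienolate (not isolated) | CC1=CC(O[Li])=COC1 | intermediate
6 | 3-methyl-5-(triisopropylsilyloxy)-2H-pyran | CC1=CC(O[Si](C(C)C)(C(C)C)C(C)C)=COC1 | intermediate
7 | 2,6-dimethyl-1,4-benzoquinone | CC1=CC(=O)C=C(C)C1=O | starting material
8 | endo Diels–Alder adduct: ring B enedione (C6=O, C7=C8–CH3, C9=O) cis-fused (5β-H, 10β-CH3) to ring A carrying the C2=C3 triisopropylsilyl enol ether, 4α-CH3 and the 1β,19-epoxy bridge | C3[C@@]1(C)C=C(O[Si](C(C)C)(C(C)C)C(C)C)[C@@H](O3)[C@]2(C)C(=O)C(C)=CC(=O)[C@H]12 | intermediate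
9 | 6α-alcohol of 8 | C3[C@@]1(C)C=C(O[Si](C(C)C)(C(C)C)C(C)C)[C@@H](O3)[C@]2(C)C(=O)C(C)=C[C@H](O)[C@H]12 | intermediate
10 | 6α-O-tert-butyldimethylsilyl ether of 9 | C3[C@@]1(C)C=C(O[Si](C(C)C)(C(C)C)C(C)C)[C@@H](O3)[C@]2(C)C(=O)C(C)=C[C@H](O[Si](C)(C)C(C)(C)C)[C@H]12 | intermediate
11 | lithium C8=C9 enolate of 10 with C7H2 (not isolated) | C3[C@@]1(C)C=C(O[Si](C(C)C)(C(C)C)C(C)C)[C@@H](O3)[C@]2(C)C(O[Li])=C(C)C[C@H](O[Si](C)(C)C(C)(C)C)[C@H]12 | intermediate
12 | C9 enol triflate (C8=C9, C7H2, 6α-OSiMe2t-Bu, C2=C3 silyl enol ether, 1β,19-epoxy) | C3[C@@]1(C)C=C(O[Si](C(C)C)(C(C)C)C(C)C)[C@@H](O3)[C@]2(C)C(OS(=O)(=O)C(F)(F)F)=C(C)C[C@H](O[Si](C)(C)C(C)(C)C)[C@H]12 | intermediate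
13 | bridged 2-ketone (1β,19-epoxy-2-oxo, C9 enol triflate, 6α-OSiMe2t-Bu) | C3[C@@]1(C)CC(=O)[C@@H](O3)[C@]2(C)C(OS(=O)(=O)C(F)(F)F)=C(C)C[C@H](O[Si](C)(C)C(C)(C)C)[C@H]12 | intermediate
14 | 19-hydroxy-2-ketone, cis-decalin (4β-CH2OH, 4α-CH3, 5β-H, 10β-CH3, 6α-OSiMe2t-Bu, C9 enol triflate) | OC[C@@]1(C)CC(=O)C[C@]2(C)C(OS(=O)(=O)C(F)(F)F)=C(C)C[C@H](O[Si](C)(C)C(C)(C)C)[C@H]12 | intermediate
15 | 19-acetate of 14 | CC(=O)OC[C@@]1(C)CC(=O)C[C@]2(C)C(OS(=O)(=O)C(F)(F)F)=C(C)C[C@H](O[Si](C)(C)C(C)(C)C)[C@H]12 | intermediate
16 | 2α-alcohol (19-OAc, 6α-OSiMe2t-Bu, C9 enol triflate) | CC(=O)OC[C@@]1(C)C[C@H](O)C[C@]2(C)C(OS(=O)(=O)C(F)(F)F)=C(C)C[C@H](O[Si](C)(C)C(C)(C)C)[C@H]12 | intermediate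
17 | 9-vinyl diene (2α-OH, 19-OAc, 6α-OSiMe2t-Bu) | CC(=O)OC[C@@]1(C)C[C@H](O)C[C@]2(C)C(C=C)=C(C)C[C@H](O[Si](C)(C)C(C)(C)C)[C@H]12 | intermediate
18 | 4-bromofuran-2(5H)-one | BrC1=CC(=O)OC1 | starting material
19 | B-(C12-alkyl)-9-borabicyclo[3.3.1]nonane from 17 (not isolated) | CC(=O)OC[C@@]1(C)C[C@H](O)C[C@]2(C)C(CCB3C4CCCC3CCC4)=C(C)C[C@H](O[Si](C)(C)C(C)(C)C)[C@H]12 | intermediate
20 | 6-O-tert-butyldimethylsilyl ether of the target | CC(=O)OC[C@@]1(C)C[C@H](O)C[C@]2(C)C(CCC3=CC(=O)OC3)=C(C)C[C@H](O[Si](C)(C)C(C)(C)C)[C@H]12 | intermediate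
21 | CNP0201970.1 (19-acetoxy-2α,6α-dihydroxy-5β-H-labda-8,13-dien-16,15-olide) | CC(=O)OC[C@@]1(C)C[C@H](O)C[C@]2(C)C(CCC3=CC(=O)OC3)=C(C)C[C@H](O)[C@H]12 | target

**Step count and risks**

Total steps: 14. Longest linear sequence: 14 steps (1 to 21).

Steps most likely to fail:

1. Step 4. The 2H-pyran diene may open by electrocyclic ring opening to the acyclic dienal before it cycloadds, and enantiofacial or regiochemical control may erode on this hindered diene. Fallback: setting out from 4 and 7, the diene is never handled. Treatment of both in one flask with i-Pr3SiOSO2CF3 and i-Pr2NEt in CH2Cl2 at −78 °C should generate 6 by soft enolisation in the presence of silyl-triflate-activated quinone and drive a Mukaiyama–Michael/Michael (double Michael) annulation. This would give the racemate, that is 8 together with its mirror-image adduct F1. Enantiopurity then comes from resolution instead of catalysis, by preparative chromatography on a chiral stationary phase, and the route is rejoined at 8.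

2. Step 11. If the other chair–chair conformer of the cis-decalin reacts, hydride enters C2 from the α face and the 2β-carbinol results (poor facial selectivity). Fallback: setting out from 14, the free C19 hydroxyl is used to deliver hydride intramolecularly. Me4N[BH(OAc)3] in MeCN/AcOH at −20 °C should bind the 4β-CH2OH group and reduce C2 from the β face to give the 2α,19-diol F2. Selective acetylation of the primary hydroxyl (AcCl, 2,4,6-collidine, CH2Cl2, −78 °C) then comes back to the route at 16.

3. Step 13. The bromobutenolide may be destroyed by aqueous base (hydroxide addition–elimination) faster than the hindered alkylborane transmetalates. Fallback: setting out from 17, hydroboration as before to 19 is followed by oxidative work-up (NaBO3·4H2O) to the C12 primary alcohol F3. Iodination of the primary hydroxyl (I2, PPh3, imidazole) gives the C12 iodide F4. A base-free nickel-catalysed reductive cross-electrophile coupling with 18 (NiBr2·MeOCH2CH2OMe, 4,4′-di-tert-butyl-2,2′-bipyridine, Zn, NaI, N,N-dimethylacetamide, rt) comes back to the route at 20.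

**Further compounds**

F1 | step 4 | mirror image of adduct 8 | C3[C@]1(C)C=C(O[Si](C(C)C)(C(C)C)C(C)C)[C@H](O3)[C@@]2(C)C(=O)C(C)=CC(=O)[C@@H]12
F2 | step 11 | 2α,19-diol (6α-OSiMe2t-Bu, C9 enol triflate) | OC[C@@]1(C)C[C@H](O)C[C@]2(C)C(OS(=O)(=O)C(F)(F)F)=C(C)C[C@H](O[Si](C)(C)C(C)(C)C)[C@H]12
F3 | step 13 | C12 primary alcohol (2α-OH, 19-OAc, 6α-OSiMe2t-Bu) | CC(=O)OC[C@@]1(C)C[C@H](O)C[C@]2(C)C(CCO)=C(C)C[C@H](O[Si](C)(C)C(C)(C)C)[C@H]12
F4 | step 13 | C12 primary iodide (2α-OH, 19-OAc, 6α-OSiMe2t-Bu) | CC(=O)OC[C@@]1(C)C[C@H](O)C[C@]2(C)C(CCI)=C(C)C[C@H](O[Si](C)(C)C(C)(C)C)[C@H]12
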